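The depsidone is cut at its lactone (O5–C=O) and its diaryl ether (O6–aryl), giving a ring A bromobenzaldehyde and a ring B chromenol. Ring B, whose four oxygens sit on C5, C6, C8 and C8a (O1), is made by thermal ring expansion of a cyclobutenone carrying a dihydropyran-5-yl group. One operation forms the C8–C8a bond, closes the benzene ring onto the pyran and delivers O8 as a free phenol, O6 as an allyl ether, O5 as a 2-(trimethylsilyl)ethoxymethyl (SEM) acetal and O1 in the ring. The precursor is 3-allyloxy-4-(2,2-dimethyl-3,4-dihydro-2H-pyran-5-yl)-4-SEM-oxycyclobut-2-enone, assembled from squaric acid and a lactone-derived vinyl bromide.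

Key step: step 8

Remark on stereochemistry: the target has no stereogenic centre; compounds 3, 6, 8, 11, 12 and 14 are racemic or transient, so no stereocontrol is needed.

Remark on protecting groups: O5 carries a SEM acetal and O6 an allyl ether, because a silyl ether on O5 would migrate or be cleaved under the basic copper coupling at O6. O6 is freed by neutral palladium catalysis, O5 by fluoride, and the methoxymethyl (MOM) ethers on O8 and ring A by acid in the last step.

Abbreviations: SEM = 2-(trimethylsilyl)ethoxymethyl; MOM = methoxymethyl; DDQ = 2,3-dichloro-5,6-dicyano-1,4-benzoquinone; DMPU = N,N'-dimethylpropyleneurea; DCC = N,N'-dicyclohexylcarbodiimide; DMAP = 4-(dimethylamino)pyridine.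

**Ring B precursor**

Step 1
Reactants: 1 squaric acid
Product: 2 diallyl squarate (3,4-bis(allyloxy)cyclobut-3-ene-1,2-dione)
Conditions: allyl alcohol, toluene, reflux, Dean–Stark trap
Reagents that add atoms: allyl alcohol, C=CCO
Why: Squaric acid is a strong vinylogous acid that is esterified by an alcohol under azeotropic removal of water (Fischer-type esterification), as is routine for dialkyl squarates.

Step 2
Reactants: 2 diallyl squarate
Product: 4 3-(allyloxy)cyclobut-3-ene-1,2-dione, via hydroxycyclobutenone 3 (not isolated)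
Conditions: LiAlH(OtBu)3, THF, −78 to −20 °C; then 6 M HCl, CH2Cl2, 0 °C to rt
Reagents that add atoms: water, O
Why: The bulky hydride adds once to a squarate carbonyl (1,2-reduction), and aqueous acid then ionises the carbinol, adds water to the vinylogous oxocarbenium ion and expels one allyloxy group, the standard reduction–hydrolysis route from dialkyl squarates to 3-alkoxycyclobutenediones.

Step 3
Reactants: 5 6,6-dimethyltetrahydro-2H-pyran-2-one
Product: 6 6,6-dimethyltetrahydro-2H-pyran-2-ol (racemic lactol)
Conditions: iBu2AlH, CH2Cl2, −78 °C; then aq. KNaC4H4O6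
Reagents that add atoms: none
Why: At −78 °C the aluminium hydride stops at the stable tetrahedral aluminium hemiacetal, the usual partial reduction of a lactone to a lactol.

Step 4
Reactants: 6 6,6-dimethyltetrahydro-2H-pyran-2-ol
Product: 7 2,2-dimethyl-3,4-dihydro-2H-pyran
Conditions: MsCl, Et3N, CH2Cl2, 0 °C to reflux; distillation
Reagents that add atoms: none
Why: Sulfonylation of the anomeric hydroxyl and amine-induced elimination through the oxocarbenium ion give the cyclic enol ether, the reaction used to turn 2-deoxy lactols into glycals.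

Step 5
Reactants: 7 2,2-dimethyl-3,4-dihydro-2H-pyran
Product: 9 5-bromo-2,2-dimethyl-3,4-dihydro-2H-pyran, via trans-dibromide 8 (not isolated)
Conditions: Br2, CH2Cl2, −78 °C; then Et3N, −78 °C to reflux
Reagents that add atoms: bromine, BrBr
Why: Electrophilic addition of bromine to the enol ether and amine-induced loss of HBr from the anomeric bromide (elimination through the oxocarbenium ion) leave bromine on the β-carbon, the established preparation of 5-bromo-3,4-dihydro-2H-pyrans.

Step 6
Reactants: 9 5-bromo-2,2-dimethyl-3,4-dihydro-2H-pyran; 4 3-(allyloxy)cyclobut-3-ene-1,2-dione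
Product: 11 3-(allyloxy)-4-(2,2-dimethyl-3,4-dihydro-2H-pyran-5-yl)-4-hydroxycyclobut-2-en-1-one (racemic), via vinyllithium 10 (not isolated)
Conditions: tBuLi (2 equiv), THF, −78 °C; then 4, −78 °C; aq. NH4Cl at −78 °C
Reagents that add atoms: none
Why: Bromine–lithium exchange gives a β-lithio enol ether that adds 1,2 to the carbonyl next to the allyloxy-bearing carbon, the more electrophilic one because the other is a vinylogous ester; the new carbinol centre is racemic and is lost in step 8.

Step 7
Reactants: 11 3-(allyloxy)-4-(2,2-dimethyl-3,4-dihydro-2H-pyran-5-yl)-4-hydroxycyclobut-2-en-1-one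
Product: 12 3-(allyloxy)-4-(2,2-dimethyl-3,4-dihydro-2H-pyran-5-yl)-4-{[2-(trimethylsilyl)ethoxy]methoxy}cyclobut-2-en-1-one (racemic)
Conditions: SEMCl, iPr2NEt, Bu4NI (cat.), CH2Cl2, rt
Reagents that add atoms: 2-(trimethylsilyl)ethoxymethyl chloride, C[Si](C)(C)CCOCCl
Why: Alkylation of the tertiary alcohol by the reactive α-chloro ether under amine base (Williamson-type acetal formation) caps the carbinol oxygen as a base-stable acetal that cannot migrate to a neighbouring phenol later and falls to fluoride.

**Key step and ring B elaboration**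

Step 8
Reactants: 12 3-(allyloxy)-4-(2,2-dimethyl-3,4-dihydro-2H-pyran-5-yl)-4-{[2-(trimethylsilyl)ethoxy]methoxy}cyclobut-2-en-1-one
Product: 15 6-(allyloxy)-2,2-dimethyl-5-{[2-(trimethylsilyl)ethoxy]methoxy}chroman-8-ol, via dienylketene 13 (not isolated), via cyclohexadienone 14 (not isolated)
Conditions: toluene (0.02 M), 110 °C, argon
Reagents that add atoms: none
Why: Heating opens the cyclobutenone by conrotatory 4π electrocyclic ring opening to dienylketene 13, which closes by disrotatory 6π electrocyclisation between the ketene carbon (future C8) and the oxygen-bearing alkene carbon of the dihydropyran (future C8a) to cyclohexadienone 14, and enolisation of the C8a hydrogen gives phenol 15. The closest known reaction is the Moore rearrangement of 4-alkenyl-4-alkoxycyclobutenones to phenols. Ring B is closed as a six-membered carbocycle in the 6π-electrocyclic mode, fused to the existing pyran across C4a–C8a. No stereocentre is created: the racemic carbinol carbon of 12 becomes aromatic C5 and the transient C8a centre of 14 is lost on enolisation. The required torquoselectivity, dihydropyranyl inward, is secured by the strong outward preference of the donor acetal oxygen on the same carbon, and the positions of the four oxygens follow from the connectivity of 12 (carbonyl to O8, allyloxy to O6, acetal to O5, ring oxygen to O1). At 110 °C the allyl vinylogous ester of 12 and the aryl allyl ether of 15 stay below the temperature of Claisen rearrangement.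

Step 9
Reactants: 15 6-(allyloxy)-2,2-dimethyl-5-{[2-(trimethylsilyl)ethoxy]methoxy}chroman-8-ol
Product: 16 6-(allyloxy)-8-(methoxymethoxy)-2,2-dimethyl-5-{[2-(trimethylsilyl)ethoxy]methoxy}chromane
Conditions: MOMCl, iPr2NEt, CH2Cl2, 0 °C to rt
Reagents that add atoms: chloromethyl methyl ether, COCCl
Why: The only free hydroxyl, O8–H, is alkylated by the α-chloro ether (Williamson-type acetal formation), and the same group is used on ring A so that all three fall together in step 21.

Step 10
Reactants: 16 6-(allyloxy)-8-(methoxymethoxy)-2,2-dimethyl-5-{[2-(trimethylsilyl)ethoxy]methoxy}chromane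
Product: 17 6-(allyloxy)-8-(methoxymethoxy)-2,2-dimethyl-5-{[2-(trimethylsilyl)ethoxy]methoxy}-2H-chromene
Conditions: DDQ, 1,4-dioxane, 80 °C
Reagents that add atoms: none
Why: DDQ abstracts hydride from benzylic C4, whose cation is stabilised by O5 and by O1 through C8a, and loss of a C3 proton gives the 2H-chromene (DDQ dehydrogenation of 2,2-dimethylchromans); with every ring oxygen capped the arene cannot go on to a quinone.

Step 11
Reactants: 17 6-(allyloxy)-8-(methoxymethoxy)-2,2-dimethyl-5-{[2-(trimethylsilyl)ethoxy]methoxy}-2H-chromene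
Product: 18 8-(methoxymethoxy)-2,2-dimethyl-5-{[2-(trimethylsilyl)ethoxy]methoxy}-2H-chromen-6-ol
Conditions: Pd(PPh3)4 (5 mol%), morpholine, THF, rt
Reagents that add atoms: none
Why: Zerovalent palladium ionises the aryl allyl ether to a π-allyl complex that morpholine captures (Tsuji–Trost deallylation), under neutral conditions that leave both acetals, the chromene and the other aryl ethers untouched.

**Ring A**

Step 12
Reactants: 19 5-bromobenzene-1,3-diol
Product: 20 2-bromo-4,6-dihydroxybenzaldehyde
Conditions: POCl3, DMF, MeCN, 0 °C to rt; then H2O, 50 °C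
Reagents that add atoms: N,N-dimethylformamide, CN(C)C=O; water, O
Why: Vilsmeier–Haack formylation of the resorcinol occurs para to one hydroxyl and ortho to the other, at the carbon next to bromine, as with orcinol; the two such positions are equivalent.

Step 13
Reactants: 20 2-bromo-4,6-dihydroxybenzaldehyde
Product: 21 2-bromo-4,6-bis(allyloxy)benzaldehyde
Conditions: allyl bromide, K2CO3, DMF, 60 °C
Reagents that add atoms: allyl bromide, C=CCBr
Why: Williamson etherification of both phenols, the hydrogen-bonded one included, proceeds in a dipolar aprotic solvent.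

Step 14
Reactants: 21 2-bromo-4,6-bis(allyloxy)benzaldehyde
Product: 23 3,5-diallyl-2-bromo-4,6-dihydroxybenzaldehyde, via monoallyl phenol 22 (not isolated)
Conditions: PhNEt2, 200 °C, argon
Reagents that add atoms: none
Why: Two aromatic Claisen rearrangements ([3,3]-sigmatropic shifts) move the allyl groups to the only two free ring carbons, C5 and C3, each ortho to an oxygen; should the 4-allyloxy group take C5 first, the 6-allyloxy group reaches C3 by the para-Claisen pathway, so the outcome does not depend on the order.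

Step 15
Reactants: 23 3,5-diallyl-2-bromo-4,6-dihydroxybenzaldehyde
Product: 24 3,5-diallyl-2-bromo-4,6-bis(methoxymethoxy)benzaldehyde
Conditions: NaH, MOMCl, DMF, 0 °C to rt
Reagents that add atoms: chloromethyl methyl ether, COCCl
Why: Both hindered phenoxides, formed irreversibly with NaH, are alkylated by the α-chloro ether (Williamson-type acetal formation), which also removes the acidic protons before the copper coupling.

Step 16
Reactants: 24 3,5-diallyl-2-bromo-4,6-bis(methoxymethoxy)benzaldehyde
Product: 25 2-bromo-4,6-bis(methoxymethoxy)-3,5-bis(3-methylbut-2-en-1-yl)benzaldehyde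
Conditions: second-generation Grubbs catalyst RuCl2(=CHPh)(H2IMes)(PCy3) (5 mol%), 2-methylbut-2-ene/CH2Cl2, 40 °C
Reagents that add atoms: 2-methylbut-2-ene, CC=C(C)C
Why: Olefin cross-metathesis of the two terminal allyl groups with excess 2-methylbut-2-ene exchanges =CH2 for =C(CH3)2, the standard conversion of allylarenes into prenylarenes, and aldehyde, aryl bromide and acetals are inert to the ruthenium carbene.

**Union and endgame**

Step 17
Reactants: 18 8-(methoxymethoxy)-2,2-dimethyl-5-{[2-(trimethylsilyl)ethoxy]methoxy}-2H-chromen-6-ol; 25 2-bromo-4,6-bis(methoxymethoxy)-3,5-bis(3-methylbut-2-en-1-yl)benzaldehyde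
Product: 26 2-{[8-(methoxymethoxy)-2,2-dimethyl-5-{[2-(trimethylsilyl)ethoxy]methoxy}-2H-chromen-6-yl]oxy}-4,6-bis(methoxymethoxy)-3,5-bis(3-methylbut-2-en-1-yl)benzaldehyde
Conditions: CuI (20 mol%), picolinic acid (40 mol%), K3PO4, DMSO, 90 °C, argon
Reagents that add atoms: none
Why: Ullmann diaryl ether synthesis, in which the copper phenoxide of 18 undergoes oxidative addition and reductive elimination at the C–Br bond activated by the ortho formyl group; since O5 and O8 carry non-migrating acetals only O6 can be arylated, and picolinic acid is a ligand suited to ortho-substituted partners.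

Step 18
Reactants: 26 diaryl ether aldehyde
Product: 27 2-{[8-(methoxymethoxy)-2,2-dimethyl-5-{[2-(trimethylsilyl)ethoxy]methoxy}-2H-chromen-6-yl]oxy}-4,6-bis(methoxymethoxy)-3,5-bis(3-methylbut-2-en-1-yl)benzoic acid
Conditions: NaClO2, NaH2PO4, 2-methylbut-2-ene (large excess), tBuOH/THF/H2O, 0 °C to rt
Reagents that add atoms: sodium chlorite, [Na+].[O-]Cl=O
Why: Pinnick oxidation converts the hindered aldehyde into the acid through its chlorous acid adduct, while excess 2-methylbut-2-ene traps hypochlorous acid before it can attack the prenyl or chromene double bonds.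

Step 19
Reactants: 27 diaryl ether acid
Product: 28 2-{[5-hydroxy-8-(methoxymethoxy)-2,2-dimethyl-2H-chromen-6-yl]oxy}-4,6-bis(methoxymethoxy)-3,5-bis(3-methylbut-2-en-1-yl)benzoic acid
Conditions: Bu4NF, THF/DMPU, 50 °C; then aq. NH4Cl
Reagents that add atoms: none
Why: Fluoride attacks silicon and the fragmentation that follows releases the O5 phenoxide (fluoride cleavage of a SEM aryl ether), whereas the three methoxymethyl ethers are inert to fluoride.

Step 20
Reactants: 28 hydroxy acid
Product: 29 Garcinisidone E tris(methoxymethyl) ether (the depsidone with O8 and both ring A phenols as methoxymethyl ethers)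
Conditions: DCC, DMAP (cat.), CH2Cl2 (0.005 M), rt
Reagents that add atoms: none
Why: Carbodiimide activation of the acid and acyl transfer to the only free hydroxyl, O5–H, held next to the diaryl ether oxygen, close the seven-membered lactone (Steglich-type lactonisation, the usual final ring closure of depsidones).

Step 21
Reactants: 29 Garcinisidone E tris(methoxymethyl) ether
Product: 30 Garcinisidone E
Conditions: 3 M HCl (aq.), MeOH/THF, rt
Reagents that add atoms: none
Why: Acid-catalysed methanolysis of the three methoxymethyl acetals liberates O8–H and the two ring A phenols, and dilute acid at room temperature is chosen so that the ortho-prenyl phenols do not cyclise and the chromene and lactone survive.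

**Compound list**

1 | squaric acid (3,4-dihydroxycyclobut-3-ene-1,2-dione) | O=C1C(O)=C(O)C1=O | starting material
2 | diallyl squarate (3,4-bis(allyloxy)cyclobut-3-ene-1,2-dione) | O=C1C(OCC=C)=C(OCC=C)C1=O | intermediate
3 | 2,3-bis(allyloxy)-4-hydroxycyclobut-2-en-1-one (racemic; not isolated) | O=C1C(OCC=C)=C(OCC=C)C1O | intermediate
4 | 3-(allyloxy)cyclobut-3-ene-1,2-dione | O=C1C=C(OCC=C)C1=O | intermediate
5 | 6,6-dimethyltetrahydro-2H-pyran-2-one | CC1(C)CCCC(=O)O1 | starting material
6 | 6,6-dimethyltetrahydro-2H-pyran-2-ol (racemic) | CC1(C)CCCC(O)O1 | intermediate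
7 | 2,2-dimethyl-3,4-dihydro-2H-pyran | CC1(C)CCC=CO1 | intermediate
8 | trans-2,3-dibromo-6,6-dimethyltetrahydro-2H-pyran (racemic, one enantiomer drawn; not isolated) | Br[C@H]1OC(C)(C)CC[C@@H]1Br | intermediate
9 | 5-bromo-2,2-dimethyl-3,4-dihydro-2H-pyran | CC1(C)CCC(Br)=CO1 | intermediate
10 | (2,2-dimethyl-3,4-dihydro-2H-pyran-5-yl)lithium (not isolated) | [Li]C1=COC(C)(C)CC1 | intermediate
11 | 3-(allyloxy)-4-(2,2-dimethyl-3,4-dihydro-2H-pyran-5-yl)-4-hydroxycyclobut-2-en-1-one (racemic) | O=C1C=C(OCC=C)C1(O)C1=COC(C)(C)CC1 | intermediate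
12 | 3-(allyloxy)-4-(2,2-dimethyl-3,4-dihydro-2H-pyran-5-yl)-4-{[2-(trimethylsilyl)ethoxy]methoxy}cyclobut-2-en-1-one (racemic) | O=C1C=C(OCC=C)C1(OCOCC[Si](C)(C)C)C1=COC(C)(C)CC1 | intermediate
13 | (3Z)-3-(allyloxy)-4-(2,2-dimethyl-3,4-dihydro-2H-pyran-5-yl)-4-{[2-(trimethylsilyl)ethoxy]methoxy}buta-1,3-dien-1-one (dienylketene; not isolated) | O=C=C/C(OCC=C)=C(OCOCC[Si](C)(C)C)\C1=COC(C)(C)CC1 | intermediate
14 | 6-(allyloxy)-2,2-dimethyl-5-{[2-(trimethylsilyl)ethoxy]methoxy}-2,3,4,8a-tetrahydro-8H-chromen-8-one (racemic; not isolated) | O=C1C=C(OCC=C)C(OCOCC[Si](C)(C)C)=C2CCC(C)(C)OC12 | intermediate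
15 | 6-(allyloxy)-2,2-dimethyl-5-{[2-(trimethylsilyl)ethoxy]methoxy}chroman-8-ol | CC1(C)CCc2c(O1)c(O)cc(OCC=C)c2OCOCC[Si](C)(C)C | intermediate
16 | 6-(allyloxy)-8-(methoxymethoxy)-2,2-dimethyl-5-{[2-(trimethylsilyl)ethoxy]methoxy}chromane | CC1(C)CCc2c(O1)c(OCOC)cc(OCC=C)c2OCOCC[Si](C)(C)C | intermediate
17 | 6-(allyloxy)-8-(methoxymethoxy)-2,2-dimethyl-5-{[2-(trimethylsilyl)ethoxy]methoxy}-2H-chromene | CC1(C)C=Cc2c(O1)c(OCOC)cc(OCC=C)c2OCOCC[Si](C)(C)C | intermediate
18 | 8-(methoxymethoxy)-2,2-dimethyl-5-{[2-(trimethylsilyl)ethoxy]methoxy}-2H-chromen-6-ol | CC1(C)C=Cc2c(O1)c(OCOC)cc(O)c2OCOCC[Si](C)(C)C | intermediate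
19 | 5-bromobenzene-1,3-diol | Oc1cc(O)cc(Br)c1 | starting material
20 | 2-bromo-4,6-dihydroxybenzaldehyde | O=Cc1c(Br)cc(O)cc1O | intermediate
21 | 2-bromo-4,6-bis(allyloxy)benzaldehyde | O=Cc1c(Br)cc(OCC=C)cc1OCC=C | intermediate
22 | 3-allyl-4-(allyloxy)-6-bromo-2-hydroxybenzaldehyde (not isolated) | O=Cc1c(Br)cc(OCC=C)c(CC=C)c1O | intermediate
23 | 3,5-diallyl-2-bromo-4,6-dihydroxybenzaldehyde | O=Cc1c(Br)c(CC=C)c(O)c(CC=C)c1O | intermediate
24 | 3,5-diallyl-2-bromo-4,6-bis(methoxymethoxy)benzaldehyde | O=Cc1c(Br)c(CC=C)c(OCOC)c(CC=C)c1OCOC | intermediate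
25 | 2-bromo-4,6-bis(methoxymethoxy)-3,5-bis(3-methylbut-2-en-1-yl)benzaldehyde | O=Cc1c(Br)c(CC=C(C)C)c(OCOC)c(CC=C(C)C)c1OCOC | intermediate
26 | 2-{[8-(methoxymethoxy)-2,2-dimethyl-5-{[2-(trimethylsilyl)ethoxy]methoxy}-2H-chromen-6-yl]oxy}-4,6-bis(methoxymethoxy)-3,5-bis(3-methylbut-2-en-1-yl)benzaldehyde | O=Cc1c(Oc2cc(OCOC)c3OC(C)(C)C=Cc3c2OCOCC[Si](C)(C)C)c(CC=C(C)C)c(OCOC)c(CC=C(C)C)c1OCOC | intermediate
27 | 2-{[8-(methoxymethoxy)-2,2-dimethyl-5-{[2-(trimethylsilyl)ethoxy]methoxy}-2H-chromen-6-yl]oxy}-4,6-bis(methoxymethoxy)-3,5-bis(3-methylbut-2-en-1-yl)benzoic acid | OC(=O)c1c(Oc2cc(OCOC)c3OC(C)(C)C=Cc3c2OCOCC[Si](C)(C)C)c(CC=C(C)C)c(OCOC)c(CC=C(C)C)c1OCOC | intermediate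
28 | 2-{[5-hydroxy-8-(methoxymethoxy)-2,2-dimethyl-2H-chromen-6-yl]oxy}-4,6-bis(methoxymethoxy)-3,5-bis(3-methylbut-2-en-1-yl)benzoic acid | OC(=O)c1c(Oc2cc(OCOC)c3OC(C)(C)C=Cc3c2O)c(CC=C(C)C)c(OCOC)c(CC=C(C)C)c1OCOC | intermediate
29 | Garcinisidone E tris(methoxymethyl) ether | CC(C)=CCc1c(OCOC)c(CC=C(C)C)c2c(c1OCOC)C(=O)Oc1c(cc(OCOC)c3c1C=CC(C)(C)O3)O2 | intermediate
30 | Garcinisidone E | CC(C)=CCc1c(O)c(CC=C(C)C)c2c(c1O)C(=O)Oc1c(cc(O)c3c1C=CC(C)(C)O3)O2 | target

**Step count**

Total step count: 21. Longest linear sequence: 14 steps (from 5 through steps 3 to 11 and 17 to 21).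

**Steps most likely to fail**

Step 17 (copper coupling). The oxidative addition at the doubly ortho-substituted bromide may be slow, so that protodebromination of 25 and oxidative decay of the electron-rich phenol 18 outrun C–O bond formation. The fallback reverses the order of the two C–O bonds, ester first and aryl ether by ring closure.
- From 17, Bu4NF in THF/DMPU removes the SEM group to give 6-(allyloxy)-8-(methoxymethoxy)-2,2-dimethyl-2H-chromen-5-ol F1.
- Aldehyde 25 is oxidised (NaClO2, NaH2PO4, 2-methylbut-2-ene) to 2-bromo-4,6-bis(methoxymethoxy)-3,5-bis(3-methylbut-2-en-1-yl)benzoic acid F2.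
- F2 is turned into its acid chloride with 1-chloro-N,N,2-trimethylprop-1-en-1-amine and acylates the sodium salt of F1 to give the depside 6-(allyloxy)-8-(methoxymethoxy)-2,2-dimethyl-2H-chromen-5-yl 2-bromo-4,6-bis(methoxymethoxy)-3,5-bis(3-methylbut-2-en-1-yl)benzoate F3.
- Pd(PPh3)4 and morpholine free O6 to give 6-hydroxy-8-(methoxymethoxy)-2,2-dimethyl-2H-chromen-5-yl 2-bromo-4,6-bis(methoxymethoxy)-3,5-bis(3-methylbut-2-en-1-yl)benzoate F4.
- Intramolecular copper-mediated O-arylation (CuI, picolinic acid, K3PO4, DMSO, high dilution) closes the seven-membered ether ring and returns to the route at 29.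

The 2,6-disubstituted aroyl group is too hindered to migrate readily from O5 to O6, and the coupling gains from being intramolecular.

Step 8 (ring expansion). The acetal oxygen may partly rotate inward, or the sensitive enol ether and ketene may decompose or oligomerise before the electrocyclisation. The fallback uses the free carbinol, whose hydroxyl has the strongest outward preference, and tells O5 from O8 afterwards by hindrance.
- From 11, heating in toluene at 110 °C under argon gives the hydroquinone 6-(allyloxy)-2,2-dimethylchromane-5,8-diol F5.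
- F5 is treated in the same flask with one equivalent of MOMCl and iPr2NEt. The less hindered O8–H (one ortho substituent) should react before O5–H (flanked by C4 and the allyloxy group), to give 6-(allyloxy)-8-(methoxymethoxy)-2,2-dimethylchroman-5-ol F6.
- SEMCl and NaH in DMF then give 16, where the route is rejoined.

Step 14 (double Claisen rearrangement). At 200 °C the formyl group may be lost through ipso attack of the migrating allyl group, the second shift may stay incomplete, or the ortho-allylphenols may cyclise to dihydrobenzofurans. The fallback is direct C-prenylation.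
- From 20, twofold C-alkylation of the dianion with 1-bromo-3-methylbut-2-ene (aq. KOH, 0 °C to rt) should give 2-bromo-4,6-dihydroxy-3,5-bis(3-methylbut-2-en-1-yl)benzaldehyde F7. Both remaining ring carbons are ortho or para to a phenoxide oxygen, and O-alkylated material is separated.
- NaH and MOMCl give 25, where the route is rejoined; steps 13 to 16 are then not needed.

Further compounds
F1 | step 17 | 6-(allyloxy)-8-(methoxymethoxy)-2,2-dimethyl-2H-chromen-5-ol | CC1(C)C=Cc2c(O1)c(OCOC)cc(OCC=C)c2O
F2 | step 17 | 2-bromo-4,6-bis(methoxymethoxy)-3,5-bis(3-methylbut-2-en-1-yl)benzoic acid | OC(=O)c1c(Br)c(CC=C(C)C)c(OCOC)c(CC=C(C)C)c1OCOC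
F3 | step 17 | 6-(allyloxy)-8-(methoxymethoxy)-2,2-dimethyl-2H-chromen-5-yl 2-bromo-4,6-bis(methoxymethoxy)-3,5-bis(3-methylbut-2-en-1-yl)benzoate | O=C(Oc1c(OCC=C)cc(OCOC)c2OC(C)(C)C=Cc12)c1c(Br)c(CC=C(C)C)c(OCOC)c(CC=C(C)C)c1OCOC
F4 | step 17 | 6-hydroxy-8-(methoxymethoxy)-2,2-dimethyl-2H-chromen-5-yl 2-bromo-4,6-bis(methoxymethoxy)-3,5-bis(3-methylbut-2-en-1-yl)benzoate | O=C(Oc1c(O)cc(OCOC)c2OC(C)(C)C=Cc12)c1c(Br)c(CC=C(C)C)c(OCOC)c(CC=C(C)C)c1OCOC
F5 | step 8 | 6-(allyloxy)-2,2-dimethylchromane-5,8-diol | CC1(C)CCc2c(O1)c(O)cc(OCC=C)c2O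
F6 | step 8 | 6-(allyloxy)-8-(methoxymethoxy)-2,2-dimethylchroman-5-ol | CC1(C)CCc2c(O1)c(OCOC)cc(OCC=C)c2O
F7 | step 14 | 2-bromo-4,6-dihydroxy-3,5-bis(3-methylbut-2-en-1-yl)benzaldehyde | O=Cc1c(Br)c(CC=C(C)C)c(O)c(CC=C(C)C)c1O
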